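**Remark on the chemistry:** the target has no stereocentre. Ring atoms are numbered from the carboxyl-bearing carbon (C1) of each benzoic acid. Methyl 2-hydroxy-4-methoxybenzoate 14 is assumed to be purchasable.

## The problem

The target 24 is a depside: two benzene rings that share no bond except one aryl ester, in which the C1 carboxyl carbon of ring A is esterified by the C4 oxygen of ring B. There is no stereocentre, so the difficulty lies in regiochemistry and functional-group compatibility. Each ring carries a 2-oxoheptyl chain ortho to its carboxyl carbon. The two resorcinol-type oxygen patterns differ only in which oxygen is methylated: C4 on ring A (C2 free), C2 on ring B (C4 acylated). The 2-(2-oxoalkyl)benzoyl motif is the weak point: under acid, heat or any activation of the carboxyl group the ketone oxygen closes onto the carbonyl and an isocoumarin forms, which in ring A would also expel ring B. The aryl ester will not survive hydroxide, alkoxide or amines, and it has to be made on a hindered 2,6-disubstituted benzoic acid. The enabling feature is on ring B: the C1 carboxyl is flanked by the C2 methoxy group and by C6, so C6–H is the only ortho hydrogen, and the C1 carboxyl/C6 2-oxoheptyl pair is a hydrolysed 3-pentylisocoumarin. Ring A shows the same arrangement (C2 oxygen, C1 carboxyl, C6–H), so one reaction type can serve both halves.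

## Retrosynthesis

**Unmasking (24 from 23 from 22).** The last bonds cut are the two O–CH2Ph bonds (C2 ether of ring A, ester of ring B) and, one step earlier, the two C–O bonds of a dioxolane on the ring A ketone. Hydrogenolysis is placed last because it is neutral: it frees the ring B keto acid and the ring A C2 hydroxyl without acid, base or heat. The ketal is removed one step before, while the ring B carboxyl is still an ester. Precursor 22 has the same skeleton, but every reactive group in it is masked.

**Depside ester (22 from 21 and 13).** The acyl C–O(aryl) bond between the rings is cut. It is the only bond joining the halves and divides the molecule into two benzoic acid derivatives of similar size; building ring A onto a preformed ester is weighed below as Alternative 3. The forward reaction is a Steglich esterification of a 2,6-disubstituted acid with an unhindered phenol. It requires the ring B carboxyl to be blocked (benzyl ester 13) and the ring A ketone to be masked (dioxolane acid 21), because an activated 2-(2-oxoalkyl)benzoic acid is captured by its own ketone oxygen before an external phenol can reach it.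

**Ring B partner (13 from 12 from 10 from 11).** The ester O–benzyl bond (13 to 12) and the ether O–benzyl bond (12 to 10) are functional-group changes. The real move is to re-close the carboxyl oxygen onto the ketone carbon and read keto acid 10 as the hydroxide adduct of isocoumarin 11. The lactone is opened before the benzyl ether is removed for two reasons. A C6 phenoxide on the isocoumarin would be conjugated with the lactone carbonyl and slow the saponification. The enol C3–C4 double bond would also be exposed to hydrogenation. Benzylation of 12 under bicarbonate then distinguishes acid from phenol by acidity alone.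

**Key disconnection (11 from 5 and 9).** Two bonds are cut: ring B C6–CH2 and the lactone O–C3 bond. The neighbouring options are lateral metalation of an ortho-toluate or halogenation and cross-coupling. Both need a C6 methyl or halide, which electrophilic substitution cannot place, because C3 and C5 are the activated positions of a resorcinol diether and C6 is not. Carboxylate-directed C–H activation goes where electrophiles do not, and ylide 9 brings the whole seven-carbon chain at the ketone oxidation level. Precursor 5 is a simple benzoic acid. The forward reaction must be site-selective and must favour C–H insertion over O-alkylation of the carboxylate.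

**Precursors of the key step (5 from 3 from 1 and 2; 9 from 6 and 7).** Only O–C bonds are cut on the arene. The C4 hydroxyl of 1 is benzylated first because the C2 hydroxyl is hydrogen-bonded to the ester; methylation and saponification follow in one flask through 4. Ylide 9 comes from C-acylation of methylide 8 (generated from 6) with hexanoyl chloride 7.

**Ring A partner (21 from 20 from 19 from 17 from 18 from 16 and 9; 16 from 14 and 2).** The same C6–CH2 and lactone C–O bonds are cut in ring A isocoumarin 18, which comes from acid 16 and the same ylide 9. This is preferred to a separate classical arene synthesis because it reuses one reagent and one set of conditions. Opening 18 gives keto acid 17. Its ketone can only be ketalised safely while the carboxyl is an ester, so an allyl ester (19) is used, then ketalisation (20) and neutral deallylation with zerovalent palladium (21). A dioxolane is chosen because it tolerates the free acid of 21 for the short time before coupling. Acid 16 is 14 after benzylation and saponification.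

## Roads not taken

**Alternative 1:** The cut is made on ring A at two ring–substituent bonds at once, C6–CH2 and C1–carbonyl, by reading the ortho carboxyl/CH2 pair as the result of an aryne σ-insertion.
- **Forward step:** a fluoride source releases the aryne from 3,5-dimethoxy-2-(trimethylsilyl)phenyl trifluoromethanesulfonate (A1). The aryne inserts into a C–CO2Me bond of dimethyl malonate (A2) and gives methyl 2,4-dimethoxy-6-(2-methoxy-2-oxoethyl)benzoate (A3).
- **Merits:** both ortho substituents arrive in one metal-free operation at ambient temperature. The regiochemistry is set by the methoxy group next to the triple bond and needs no blocking group.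
- **Weak points:** the side arm of A3 is an acetate, so the aliphatic ester must be differentiated from the benzoate and taken to the pentyl ketone, with lactonisation as a risk on the way. Both ring oxygens are methyl ethers, so ring A needs a selective C2 demethylation. Ring B (C2 methoxy, C4 free) cannot be reached from A3 without an unselective demethylation, so it needs a second route. A1 itself costs several steps.
- **Comparison:** Alternative 1 is better in using no precious metal and no directing group. The chosen plan offers in return a reagent (9) that installs the complete chain at the right oxidation level, acids (5, 16) that are close to commercial esters, and one reaction for both rings.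

**Alternative 2:** Ring A itself is cut, at C1–C6 and C2–C3, and built from acyclic pieces.
- **Forward step:** the anion of A2 adds to the β carbon of (E)-5-(2-pentyl-1,3-dioxolan-2-yl)pent-3-en-2-one (A4). The methyl ketone enolate then closes onto an ester group to give methyl 2-hydroxy-4-oxo-6-[(2-pentyl-1,3-dioxolan-2-yl)methyl]cyclohex-1-ene-1-carboxylate (A5, racemic). Dehydrogenation would give the resorcylate.
- **Merits:** cheap reagents and no transition metal. The ring A ketone is a dioxolane from the start, which the chosen route needs steps 11 to 13 to arrange; here Alternative 2 is ahead. After aromatisation the chelated C2 hydroxyl allows selective C4 methylation.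
- **Weak points:** A4 has a methylene between enone and ketal carbon, so alkoxide base can deprotonate there and deconjugate the enone in competition with conjugate addition. A4 needs several steps. Aromatisation needs an oxidant or a halogenation–elimination sequence beside the ketal. The stereocentre of A5 is made only to be destroyed. The product is a methyl 2,6-disubstituted benzoate whose hydrolysis to the acid is slow. Ring B is again left to another route.
- **Comparison:** the chosen plan gives up the ready-made ketal but gains a much shorter access to the substituted arene, an acid that is free from the start, and coverage of both halves.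

**Alternative 3:** The cut is again inside ring A, at C1–C2 and C5–C6, but with the depside ester already in place.
- **Forward step:** the diene [(1,3-dimethoxybuta-1,3-dien-1-yl)oxy]trimethylsilane (A6) adds in a Diels–Alder reaction to the aryl alk-2-ynoate A7 (the ring B phenol acylated by a 4-(2-pentyl-1,3-dioxolan-2-yl)but-2-ynoyl group). The adduct aromatises with loss of one alkoxy and the silyl group to the protected depside A8.
- **Merits:** this is the most convergent plan. A8 already has the free C2 hydroxyl and C4 methoxy of ring A, with no ring A protecting group. The ester bond is made on an unhindered alkynoic acid, so the hindered esterification (step 14 here) is avoided. These are genuine advantages.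
- **Weak points:** a β-alkyl ynoate is a sluggish dienophile, and the heat it needs competes with decomposition of A6. The propargylic methylene between alkyne and ketal invites isomerisation to an allenoate. The aryl ynoate is an activated ester that the ketene acetal end of A6 can cleave. A7 still requires ring B with its own 2-oxoheptyl arm (a ketal-protected relative of 13), plus a functionalised butynoic acid. The uncertain step comes last and consumes the most valuable intermediate.
- **Comparison:** the chosen plan places its uncertain C–H step at the start, on cheap acids. It pays for this with a hindered esterification and protecting-group steps on ring A.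

Key step: step 4

## Steps

Step 1
Reactants: 1 methyl 2,4-dihydroxybenzoate; 2 benzyl bromide
Product: 3 methyl 4-(benzyloxy)-2-hydroxybenzoate
Conditions: K2CO3 (1.1 equiv), acetone, reflux
Reagents that add atoms: none
Why: Williamson ether synthesis; the C2 hydroxyl is held in a hydrogen bond to the ester carbonyl, so the more acidic and more accessible C4 phenoxide should be alkylated selectively.

Step 2
Reactants: 3 methyl 4-(benzyloxy)-2-hydroxybenzoate
Product: 5 4-(benzyloxy)-2-methoxybenzoic acid, via methyl 4-(benzyloxy)-2-methoxybenzoate 4 (not isolated)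
Conditions: MeI (excess), K2CO3, acetone, reflux; solvent removed; 2 M NaOH, MeOH, 65 °C; then 2 M HCl, 0 °C
Reagents that add atoms: iodomethane, CI; sodium hydroxide (its oxygen ends in the carboxyl group), [Na+].[OH-]
Why: Williamson methylation of the chelated phenol under forcing conditions, then saponification of a benzoate that has only one ortho substituent and should hydrolyse readily; the benzyl ether is inert to both.

Step 3
Reactants: 6 trimethylsulfoxonium iodide; 7 hexanoyl chloride
Product: 9 1-[dimethyl(oxo)-lambda6-sulfanylidene]heptan-2-one, via dimethylsulfoxonium methylide 8 (not isolated)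
Conditions: 6 (3 equiv), KOtBu (3 equiv), THF, reflux; then 7 (1 equiv), 0 °C to rt
Reagents that add atoms: none
Why: Corey–Chaykovsky-type ylide generation followed by C-acylation; a second equivalent of 8 deprotonates the acylated sulfoxonium salt, and the carbonyl-stabilised ylide 9 should not react further with the acid chloride.

Step 4
Reactants: 5 4-(benzyloxy)-2-methoxybenzoic acid; 9 1-[dimethyl(oxo)-lambda6-sulfanylidene]heptan-2-one
Product: 11 6-(benzyloxy)-8-methoxy-3-pentyl-1H-isochromen-1-one, via 4-(benzyloxy)-2-methoxy-6-(2-oxoheptyl)benzoic acid 10 (not isolated)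
Conditions: 9 (1.5 equiv), [Cp*RhCl2]2 (4 mol%), AgSbF6 (16 mol%), NaOAc (30 mol%), HFIP, 80 °C
Reagents that add atoms: none
Why: Carboxylate-assisted concerted metalation–deprotonation by the cationic Cp*Rh catalyst of trivalent rhodium gives a five-membered rhodacycle at C6; ylide 9 binds through carbon, loses dimethyl sulfoxide to form a rhodium carbene, and migratory insertion followed by protodemetalation forms the C6–CH2 bond and releases keto acid 10. The closest known reaction type is the carboxylate-directed ortho C–H acylmethylation of benzoic acids with sulfoxonium ylides that ends in 3-substituted isocoumarins. The pyranone ring then closes by 6-exo-trig addition of the carboxyl oxygen to the ketone carbonyl and loss of water, which the hot, weakly acidic fluoroalcohol medium should promote. No stereocentre is formed. The step needs site selectivity, which is secured because the C2 methoxy group occupies one ortho position and leaves C6–H as the only hydrogen within reach of the carboxylate, so neither a regioisomer nor a double alkylation can arise. It also needs C–H insertion to outrun O-alkylation of the carboxylate by protonated ylide, which the acetate buffer and the fast carbene pathway should ensure.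

Step 5
Reactants: 11 6-(benzyloxy)-8-methoxy-3-pentyl-1H-isochromen-1-one
Product: 10 4-(benzyloxy)-2-methoxy-6-(2-oxoheptyl)benzoic acid
Conditions: 2 M KOH, MeOH, reflux; then 1 M HCl to pH 3, 0 °C
Reagents that add atoms: potassium hydroxide (its oxygen ends in the carboxyl group), [K+].[OH-]
Why: Saponification of an enol lactone; hydroxide adds to C1, the ring oxygen leaves as the ketone enolate, and carboxylate formation makes the opening irreversible. Cold acidification in water should give the keto acid without re-closure.

Step 6
Reactants: 10 4-(benzyloxy)-2-methoxy-6-(2-oxoheptyl)benzoic acid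
Product: 12 4-hydroxy-2-methoxy-6-(2-oxoheptyl)benzoic acid
Conditions: H2 (1 atm), 10% Pd/C, EtOAc, rt
Reagents that add atoms: none
Why: Hydrogenolysis of an aryl benzyl ether; the dialkyl-type ketone and the acid are inert under these conditions, and no enol double bond is left to be reduced.

Step 7
Reactants: 12 4-hydroxy-2-methoxy-6-(2-oxoheptyl)benzoic acid; 2 benzyl bromide
Product: 13 benzyl 4-hydroxy-2-methoxy-6-(2-oxoheptyl)benzoate
Conditions: KHCO3 (1.1 equiv), 2 (1.05 equiv), DMF, rt to 40 °C
Reagents that add atoms: none
Why: Carboxylate O-alkylation; bicarbonate deprotonates only the carboxylic acid, so the phenol and the ketone α-positions should stay untouched.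

Step 8
Reactants: 14 methyl 2-hydroxy-4-methoxybenzoate; 2 benzyl bromide
Product: 16 2-(benzyloxy)-4-methoxybenzoic acid, via methyl 2-(benzyloxy)-4-methoxybenzoate 15 (not isolated)
Conditions: K2CO3, KI (cat.), acetone, reflux; solvent removed; 2 M NaOH, MeOH, 65 °C; then 2 M HCl, 0 °C
Reagents that add atoms: sodium hydroxide (its oxygen ends in the carboxyl group), [Na+].[OH-]
Why: Williamson benzylation of the chelated phenol (iodide catalysis) followed by saponification; excess benzyl bromide ends as neutral benzyl alcohol and is removed by extraction of the carboxylate.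

Step 9
Reactants: 16 2-(benzyloxy)-4-methoxybenzoic acid; 9 1-[dimethyl(oxo)-lambda6-sulfanylidene]heptan-2-one
Product: 18 8-(benzyloxy)-6-methoxy-3-pentyl-1H-isochromen-1-one, via 2-(benzyloxy)-4-methoxy-6-(2-oxoheptyl)benzoic acid 17 (not isolated)
Conditions: 9 (1.5 equiv), [Cp*RhCl2]2 (4 mol%), AgSbF6 (16 mol%), NaOAc (30 mol%), HFIP, 80 °C
Reagents that add atoms: none
Why: The same carboxylate-directed C–H acylmethylation and 6-exo-trig lactonisation as in step 4; the C2 benzyloxy group blocks one ortho position, so only C6–H can be activated.

Step 10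
Reactants: 18 8-(benzyloxy)-6-methoxy-3-pentyl-1H-isochromen-1-one
Product: 17 2-(benzyloxy)-4-methoxy-6-(2-oxoheptyl)benzoic acid
Conditions: 2 M KOH, MeOH, reflux; then 1 M HCl to pH 3, 0 °C
Reagents that add atoms: potassium hydroxide (its oxygen ends in the carboxyl group), [K+].[OH-]
Why: Saponification of the enol lactone as in step 5; the benzyl and methyl ethers are stable to hydroxide.

Step 11
Reactants: 17 2-(benzyloxy)-4-methoxy-6-(2-oxoheptyl)benzoic acid
Product: 19 prop-2-en-1-yl 2-(benzyloxy)-4-methoxy-6-(2-oxoheptyl)benzoate
Conditions: allyl bromide (1.2 equiv), KHCO3 (1.2 equiv), DMF, rt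
Reagents that add atoms: allyl bromide, C=CCBr
Why: Carboxylate O-alkylation under bicarbonate, which is too weak to enolise the benzylic ketone; the carboxyl group is never activated, so no isocoumarin can form.

Step 12
Reactants: 19 prop-2-en-1-yl 2-(benzyloxy)-4-methoxy-6-(2-oxoheptyl)benzoate
Product: 20 prop-2-en-1-yl 2-(benzyloxy)-4-methoxy-6-[(2-pentyl-1,3-dioxolan-2-yl)methyl]benzoate
Conditions: Me3SiOCH2CH2OSiMe3 (2 equiv), TMSOTf (5 mol%), CH2Cl2, −78 to −20 °C; pyridine quench
Reagents that add atoms: 1,2-bis(trimethylsilyloxy)ethane, C[Si](C)(C)OCCO[Si](C)(C)C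
Why: Silyl triflate-catalysed ketalisation of an unhindered ketone, driven by formation of hexamethyldisiloxane; the aprotic low-temperature conditions should leave the hindered allyl ester no path to lactonise.

Step 13
Reactants: 20 prop-2-en-1-yl 2-(benzyloxy)-4-methoxy-6-[(2-pentyl-1,3-dioxolan-2-yl)methyl]benzoate
Product: 21 2-(benzyloxy)-4-methoxy-6-[(2-pentyl-1,3-dioxolan-2-yl)methyl]benzoic acid
Conditions: Pd(PPh3)4 (3 mol%), morpholine (5 equiv), THF, rt; cold pH 4 citrate work-up, used at once
Reagents that add atoms: none
Why: Tsuji–Trost-type deallylation; zerovalent palladium ionises the allyl ester to a π-allyl complex that morpholine captures. The ketal and the benzyl ether are untouched under these neutral conditions, which a hydrolytic cleavage of so hindered an ester could not offer.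

Step 14
Reactants: 21 2-(benzyloxy)-4-methoxy-6-[(2-pentyl-1,3-dioxolan-2-yl)methyl]benzoic acid; 13 benzyl 4-hydroxy-2-methoxy-6-(2-oxoheptyl)benzoate
Product: 22 benzyl 4-({2-(benzyloxy)-4-methoxy-6-[(2-pentyl-1,3-dioxolan-2-yl)methyl]benzoyl}oxy)-2-methoxy-6-(2-oxoheptyl)benzoate
Conditions: DCC (1.2 equiv), DMAP (0.2 equiv), CH2Cl2, 0 °C to rt
Reagents that add atoms: none
Why: Steglich esterification; DMAP carries the hindered acyl group from the O-acylisourea to the unhindered C4 phenol of 13. The ring A ketone is masked and cannot capture the activated carboxyl, and the ring B ketone sits next to an unactivated benzyl ester.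

Step 15
Reactants: 22 benzyl 4-({2-(benzyloxy)-4-methoxy-6-[(2-pentyl-1,3-dioxolan-2-yl)methyl]benzoyl}oxy)-2-methoxy-6-(2-oxoheptyl)benzoate
Product: 23 benzyl 4-{[2-(benzyloxy)-4-methoxy-6-(2-oxoheptyl)benzoyl]oxy}-2-methoxy-6-(2-oxoheptyl)benzoate
Conditions: 1 M HCl, THF, 20 °C
Reagents that add atoms: water, O
Why: Acid-catalysed ketal hydrolysis through the oxocarbenium ion; dilute aqueous acid at ambient temperature should leave the aryl ester, the benzyl ester and the benzyl ether intact.

Step 16
Reactants: 23 benzyl 4-{[2-(benzyloxy)-4-methoxy-6-(2-oxoheptyl)benzoyl]oxy}-2-methoxy-6-(2-oxoheptyl)benzoate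
Product: 24 4-{[2-hydroxy-4-methoxy-6-(2-oxoheptyl)benzoyl]oxy}-2-methoxy-6-(2-oxoheptyl)benzoic acid (CNP0177576.0)
Conditions: H2 (1 atm), 10% Pd/C, EtOAc, rt
Reagents that add atoms: none
Why: Hydrogenolysis of the benzyl ether and the benzyl ester in one neutral operation; the depside ester and both ketones are not reduced, and the freed C2 hydroxyl hydrogen-bonds to the depside carbonyl as in the natural compound.

## Compound list

1 | methyl 2,4-dihydroxybenzoate | COC(=O)c1ccc(O)cc1O | starting material
2 | benzyl bromide | BrCc1ccccc1 | starting material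
3 | methyl 4-(benzyloxy)-2-hydroxybenzoate | COC(=O)c1ccc(OCc2ccccc2)cc1O | intermediate
4 | methyl 4-(benzyloxy)-2-methoxybenzoate | COC(=O)c1ccc(OCc2ccccc2)cc1OC | intermediate
5 | 4-(benzyloxy)-2-methoxybenzoic acid | COc1cc(OCc2ccccc2)ccc1C(=O)O | intermediate
6 | trimethylsulfoxonium iodide | C[S+](C)(C)=O.[I-] | starting material
7 | hexanoyl chloride | CCCCCC(Cl)=O | starting material
8 | dimethylsulfoxonium methylide | C=S(C)(C)=O | intermediate
9 | 1-[dimethyl(oxo)-lambda6-sulfanylidene]heptan-2-one | CCCCCC(=O)C=S(C)(C)=O | intermediate
10 | 4-(benzyloxy)-2-methoxy-6-(2-oxoheptyl)benzoic acid | CCCCCC(=O)Cc1cc(OCc2ccccc2)cc(OC)c1C(=O)O | intermediate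
11 | 6-(benzyloxy)-8-methoxy-3-pentyl-1H-isochromen-1-one | CCCCCc1cc2cc(OCc3ccccc3)cc(OC)c2c(=O)o1 | intermediate
12 | 4-hydroxy-2-methoxy-6-(2-oxoheptyl)benzoic acid | CCCCCC(=O)Cc1cc(O)cc(OC)c1C(=O)O | intermediate
13 | benzyl 4-hydroxy-2-methoxy-6-(2-oxoheptyl)benzoate | CCCCCC(=O)Cc1cc(O)cc(OC)c1C(=O)OCc1ccccc1 | intermediate
14 | methyl 2-hydroxy-4-methoxybenzoate | COC(=O)c1ccc(OC)cc1O | starting material
15 | methyl 2-(benzyloxy)-4-methoxybenzoate | COC(=O)c1ccc(OC)cc1OCc1ccccc1 | intermediate
16 | 2-(benzyloxy)-4-methoxybenzoic acid | COc1ccc(C(=O)O)c(OCc2ccccc2)c1 | intermediate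
17 | 2-(benzyloxy)-4-methoxy-6-(2-oxoheptyl)benzoic acid | CCCCCC(=O)Cc1cc(OC)cc(OCc2ccccc2)c1C(=O)O | intermediate
18 | 8-(benzyloxy)-6-methoxy-3-pentyl-1H-isochromen-1-one | CCCCCc1cc2cc(OC)cc(OCc3ccccc3)c2c(=O)o1 | intermediate
19 | prop-2-en-1-yl 2-(benzyloxy)-4-methoxy-6-(2-oxoheptyl)benzoate | CCCCCC(=O)Cc1cc(OC)cc(OCc2ccccc2)c1C(=O)OCC=C | intermediate
20 | prop-2-en-1-yl 2-(benzyloxy)-4-methoxy-6-[(2-pentyl-1,3-dioxolan-2-yl)methyl]benzoate | CCCCCC1(Cc2cc(OC)cc(OCc3ccccc3)c2C(=O)OCC=C)OCCO1 | intermediate
21 | 2-(benzyloxy)-4-methoxy-6-[(2-pentyl-1,3-dioxolan-2-yl)methyl]benzoic acid | CCCCCC1(Cc2cc(OC)cc(OCc3ccccc3)c2C(=O)O)OCCO1 | intermediate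
22 | benzyl 4-({2-(benzyloxy)-4-methoxy-6-[(2-pentyl-1,3-dioxolan-2-yl)methyl]benzoyl}oxy)-2-methoxy-6-(2-oxoheptyl)benzoate | CCCCCC1(Cc2cc(OC)cc(OCc3ccccc3)c2C(=O)Oc2cc(CC(=O)CCCCC)c(C(=O)OCc3ccccc3)c(OC)c2)OCCO1 | intermediate
23 | benzyl 4-{[2-(benzyloxy)-4-methoxy-6-(2-oxoheptyl)benzoyl]oxy}-2-methoxy-6-(2-oxoheptyl)benzoate | CCCCCC(=O)Cc1cc(OC)cc(OCc2ccccc2)c1C(=O)Oc1cc(CC(=O)CCCCC)c(C(=O)OCc2ccccc2)c(OC)c1 | intermediate
24 | 4-{[2-hydroxy-4-methoxy-6-(2-oxoheptyl)benzoyl]oxy}-2-methoxy-6-(2-oxoheptyl)benzoic acid | CCCCCC(=O)Cc1cc(OC)cc(O)c1C(=O)Oc1cc(CC(=O)CCCCC)c(C(=O)O)c(OC)c1 | target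

## Step count and risk

Total step count: 16. Longest linear sequence: 9 steps (1, 2, 4, 5, 6, 7, 14, 15, 16 from compound 1; equally 8 to 16 from compound 14).

**Step 4 (key step).** The most likely failure is that the protonated ylide alkylates the carboxylate oxygen, or that the electron-rich acid undergoes protodecarboxylation, before cyclometalation occurs, so that conversion stalls. Incomplete cyclodehydration is harmless, since 10 is the product of step 5. The fallback uses stoichiometric directed metalation from 5. The acid chloride of 5 and Et2NH give 4-(benzyloxy)-N,N-diethyl-2-methoxybenzamide F1. Amide-directed ortho-lithiation (s-BuLi, TMEDA, THF, −78 °C) and MeI give 4-(benzyloxy)-N,N-diethyl-2-methoxy-6-methylbenzamide F2. Lateral lithiation (LiN(iPr)2, −78 °C) and acylation with N-methoxy-N-methylhexanamide give 4-(benzyloxy)-N,N-diethyl-2-methoxy-6-(2-oxoheptyl)benzamide F3. Hot acetic acid closes F3 to 11.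

**Step 9.** The benzyloxy group next to the directing carboxylate in 16 may slow cyclometalation by twisting the carboxylate, or may be cleaved in the Lewis-acidic fluoroalcohol medium. The fallback derives ring A from the ring B isocoumarin 11 and needs no second annulation. BBr3 (CH2Cl2, −78 °C to rt) removes both ether groups of 11 to give 6,8-dihydroxy-3-pentyl-1H-isochromen-1-one F4. MeI/K2CO3 in acetone methylates only the non-chelated C6 hydroxyl to give 8-hydroxy-6-methoxy-3-pentyl-1H-isochromen-1-one F5. BnBr/K2CO3 in DMF at 60 °C benzylates the chelated C8 hydroxyl and returns to 18.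

**Step 12.** Under the silyl triflate the neighbouring ester carbonyl may capture the activated ketone, so that the keto ester lactonises back to 18 with loss of the allyl group; the ketal may also re-open on work-up. The fallback changes the mask to a dithioketal, which forms fast and irreversibly and is indifferent to acid. Ethane-1,2-dithiol and BF3·OEt2 (CH2Cl2, 0 °C) convert 19 into prop-2-en-1-yl 2-(benzyloxy)-4-methoxy-6-[(2-pentyl-1,3-dithiolan-2-yl)methyl]benzoate F6. Deallylation as in step 13 gives 2-(benzyloxy)-4-methoxy-6-[(2-pentyl-1,3-dithiolan-2-yl)methyl]benzoic acid F7. Esterification with 13 as in step 14 gives benzyl 4-({2-(benzyloxy)-4-methoxy-6-[(2-pentyl-1,3-dithiolan-2-yl)methyl]benzoyl}oxy)-2-methoxy-6-(2-oxoheptyl)benzoate F8. Alkylative hydrolysis (MeI, CaCO3, aqueous MeCN, 40 °C) returns to 23.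

**Step 14.** The 2,6-disubstituted O-acylisourea may be attacked too slowly by the phenol and rearrange to the N-acylurea, or a dioxolane oxygen may participate at the activated carboxyl. The fallback preforms the acyl chloride under neutral conditions. Treatment of 21 with 1-chloro-N,N,2-trimethylprop-1-en-1-amine (CH2Cl2, 0 °C) gives 2-(benzyloxy)-4-methoxy-6-[(2-pentyl-1,3-dioxolan-2-yl)methyl]benzoyl chloride F9. Phenol 13 with Et3N and DMAP (cat.) then gives 22.

**Step 15.** Once the ring A ketone is free, acid may promote acyl transfer: the enol attacks the neighbouring aryl ester, which lacks a stabilising hydrogen bond while C2 is benzylated, and ring B is expelled. The fallback inverts the last two operations. Hydrogenolysis of 22 (H2, Pd/C, EtOAc) gives 4-({2-hydroxy-4-methoxy-6-[(2-pentyl-1,3-dioxolan-2-yl)methyl]benzoyl}oxy)-2-methoxy-6-(2-oxoheptyl)benzoic acid F10, in which the C2 hydroxyl is hydrogen-bonded to the depside carbonyl as in the natural compound. Ketal removal (In(OTf)3 cat., wet acetone, rt) then gives 24 directly.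

## Further compounds

F1 | step 4 | 4-(benzyloxy)-N,N-diethyl-2-methoxybenzamide | CCN(CC)C(=O)c1ccc(OCc2ccccc2)cc1OC
F2 | step 4 | 4-(benzyloxy)-N,N-diethyl-2-methoxy-6-methylbenzamide | CCN(CC)C(=O)c1c(C)cc(OCc2ccccc2)cc1OC
F3 | step 4 | 4-(benzyloxy)-N,N-diethyl-2-methoxy-6-(2-oxoheptyl)benzamide | CCCCCC(=O)Cc1cc(OCc2ccccc2)cc(OC)c1C(=O)N(CC)CC
F4 | step 9 | 6,8-dihydroxy-3-pentyl-1H-isochromen-1-one | CCCCCc1cc2cc(O)cc(O)c2c(=O)o1
F5 | step 9 | 8-hydroxy-6-methoxy-3-pentyl-1H-isochromen-1-one | CCCCCc1cc2cc(OC)cc(O)c2c(=O)o1
F6 | step 12 | prop-2-en-1-yl 2-(benzyloxy)-4-methoxy-6-[(2-pentyl-1,3-dithiolan-2-yl)methyl]benzoate | CCCCCC1(Cc2cc(OC)cc(OCc3ccccc3)c2C(=O)OCC=C)SCCS1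
F7 | step 12 | 2-(benzyloxy)-4-methoxy-6-[(2-pentyl-1,3-dithiolan-2-yl)methyl]benzoic acid | CCCCCC1(Cc2cc(OC)cc(OCc3ccccc3)c2C(=O)O)SCCS1
F8 | step 12 | benzyl 4-({2-(benzyloxy)-4-methoxy-6-[(2-pentyl-1,3-dithiolan-2-yl)methyl]benzoyl}oxy)-2-methoxy-6-(2-oxoheptyl)benzoate | CCCCCC1(Cc2cc(OC)cc(OCc3ccccc3)c2C(=O)Oc2cc(CC(=O)CCCCC)c(C(=O)OCc3ccccc3)c(OC)c2)SCCS1
F9 | step 14 | 2-(benzyloxy)-4-methoxy-6-[(2-pentyl-1,3-dioxolan-2-yl)methyl]benzoyl chloride | CCCCCC1(Cc2cc(OC)cc(OCc3ccccc3)c2C(=O)Cl)OCCO1
F10 | step 15 | 4-({2-hydroxy-4-methoxy-6-[(2-pentyl-1,3-dioxolan-2-yl)methyl]benzoyl}oxy)-2-methoxy-6-(2-oxoheptyl)benzoic acid | CCCCCC1(Cc2cc(OC)cc(O)c2C(=O)Oc2cc(CC(=O)CCCCC)c(C(=O)O)c(OC)c2)OCCO1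
A1 | alternative 1 | 3,5-dimethoxy-2-(trimethylsilyl)phenyl trifluoromethanesulfonate | COc1cc(OC)c([Si](C)(C)C)c(OS(=O)(=O)C(F)(F)F)c1
A2 | alternative 1 | dimethyl malonate | COC(=O)CC(=O)OC
A3 | alternative 1 | methyl 2,4-dimethoxy-6-(2-methoxy-2-oxoethyl)benzoate | COC(=O)Cc1cc(OC)cc(OC)c1C(=O)OC
A4 | alternative 2 | (E)-5-(2-pentyl-1,3-dioxolan-2-yl)pent-3-en-2-one | CCCCCC1(C/C=C/C(C)=O)OCCO1
A5 | alternative 2 | methyl 2-hydroxy-4-oxo-6-[(2-pentyl-1,3-dioxolan-2-yl)methyl]cyclohex-1-ene-1-carboxylate (racemic, one enantiomer drawn) | COC(=O)C1=C(O)CC(=O)C[C@@H]1CC1(CCCCC)OCCO1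
A6 | alternative 3 | [(1,3-dimethoxybuta-1,3-dien-1-yl)oxy]trimethylsilane | COC(=C)C=C(OC)O[Si](C)(C)C
A7 | alternative 3 | benzyl 2-methoxy-4-{[4-(2-pentyl-1,3-dioxolan-2-yl)but-2-ynoyl]oxy}-6-[(2-pentyl-1,3-dioxolan-2-yl)methyl]benzoate | CCCCCC1(CC#CC(=O)Oc2cc(CC3(CCCCC)OCCO3)c(C(=O)OCc3ccccc3)c(OC)c2)OCCO1
A8 | alternative 3 | benzyl 4-({2-hydroxy-4-methoxy-6-[(2-pentyl-1,3-dioxolan-2-yl)methyl]benzoyl}oxy)-2-methoxy-6-[(2-pentyl-1,3-dioxolan-2-yl)methyl]benzoate | CCCCCC1(Cc2cc(OC)cc(O)c2C(=O)Oc2cc(CC3(CCCCC)OCCO3)c(C(=O)OCc3ccccc3)c(OC)c2)OCCO1
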